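At early times the birch run is already flat: rings read 52.2% at 1.00 min and 51.2% at 12.0 min.

| setting | alder | birch | larch | flask |
|---|---|---|---|---|
| first end groups | 0.067 M | 0.15 M | 0.10 M | 0.10 M |
| second end groups | 0.098 M | 0.098 M | 0.049 M | 0.0980 M |
| remark | run made earlier | run made earlier | run made earlier |  |
| time |  |  |  | 12 min |

| run | time / min | links / % | rings / % |
|---|---|---|---|
| alder | 3.00 | 3.6 | 74.1 |
| alder | 6.00 | 1.8 | 73.6 |
| alder | 10.0 | 0.8 | 73.5 |
| alder | 12.0 | 0.9 | 74.5 |
| birch | 1.00 | 7.3 | 52.2 |
| birch | 2.00 | 7.4 | 51.5 |
| birch | 5.00 | 6.8 | 51.1 |
| birch | 12.0 | 6.6 | 51.2 |
| larch | 1.00 | 3.2 | 42.4 |
| larch | 2.00 | 2.2 | 43.0 |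
| larch | 5.00 | 2.6 | 43.9 |
| larch | 12.0 | 3.2 | 42.6 |

(scatter of a reading: 0.5 percentage points)

- the reaction counts as stopped when no species that holds the first end groups changes by six tenths of a point or more over the second half of the time

* at 12 min, what has stopped the reaction, if anything has (forward and back rates have come level / the second end groups has run out first / it is still moving / all of the first end groups has reacted)
* amount of links at 12 min, in percent of the first end groups charged
* amount of rings at 12 min, in percent of the first end groups charged
* amount of isomer of the product at 12 min, in percent of the first end groups charged

Let a and b be the charges of first and second end groups. If each first end group takes one second end group, the fraction of first end groups left is at least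

1 − b/a = 34.7% in birch, 2.00% in the flask.

So I read birch's stop as the second end groups running out, the limiting reagent, with less charged than the first. The flask has the same ordering, so I expect the same stop there. Now I average the four ring readings of birch:

σ = rings × a/b = 78.8%.

This σ, the rings formed per second end group charged, is what I carry. Larch, with half of that second charge, reads 87.7%, so σ is not one constant. Larch differs from birch in a as well as in b, and following b is my assumption. The flask shares birch's b, which gives

rings = σ b/a = 77.2%.

The weak link is that birch's a is not the flask's. Alder tests it. Its b matches birch's, but I take roughly 0.067 M of its second end groups to be spent. Subtracting larch from birch gives a share for the upper part of the second charge: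

69.9%.

Using this share, then larch's for the remainder, I get 74.7% rings for alder, and its readings average 73.9%. So I commit to 77.2% of rings for the flask, which leaves about 20.8% of the first end groups charged for links, isomer and anything else made with second end groups.

The forecast differs: forward and back rates have come level, links 3.3%, rings 66%, isomer 3.5%, the rings from “A rough mass-action constant from the three runs”.

The flask gives: the second end groups has run out first, links 8.59%, rings 76.3%, isomer 9.45%.

    first end groups + second end groups → rings, rate k1*[first end groups] as long as [second end groups] is above zero (k = 0.217 s⁻¹)
    second end groups + links → over-reaction product (k = 0.505 M⁻¹ s⁻¹)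
    first end groups + second end groups → links (k = 1.24 M⁻¹ s⁻¹)
    links ⇌ isomer of the product (K = 1.10, k = 0.0108 s⁻¹)

At 12.0 min the flask holds 0% of its second end groups and 3.8% of its first, with rings at 76.3% against my 77.2%. The neighbour with 0.17 M of first end groups keeps the same b, so σ b/a gives 45.4% of rings, with at least 42.4% of first left. That neighbour ends with 45.5% of rings, 0% of its second end groups and 43% of its first.

The runs stem from a simulated flask from invented constants; noise was put on by code.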